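**Retrosynthetic overview**

1. The last bond is C17–C18, made by Stille coupling of the stannyl hexaene-dione 15 with the iodovinyl tetrahydrofuran acid 26; no protecting groups remain at that stage.
2. 15 comes from a Wittig reaction (C8=C9) of keto-ylide 8 with stannyl tetraenal 14. 8 comes from the 2,3-dioxobutane bis-ylide 6 and (R)-2-methylbutanal, whose stereocentre is set by asymmetric hydrogenation of tiglic acid.
3. 14 comes from glutaconaldehyde salt by bromination, two-carbon Wittig homologation and Stille coupling with (E)-1,2-bis(tributylstannyl)ethene.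
4. The only ring, the tetrahydrofuran, is closed as a 2-deoxyfuranoside from the D-proline aldol adduct of 2,2-dimethyl-1,3-dioxan-5-one and 3,3-diethoxypropanal, which sets ring C2 and C3. Ketol cleavage then gives the ester.
5. Ring C5 and the C5–C19 bond come from a hydroxyl-directed alkenylboronate addition to the furanosyl oxocarbenium ion (new), followed by iododesilylation and saponification.

Assumption: acyclic carbons are numbered C1 (ethyl CH3) to C19 (alkene carbon on the ring) and ring atoms O1, C2 (CO2H), C3 (OH), C4, C5. The target is (2R,3R,5R) in the ring and (R) at chain C3. All starting materials are achiral and taken as catalogue items.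

**Route**

Step 1
Reactants: 1 tiglic acid ((2E)-2-methylbut-2-enoic acid)
Product: 2 (R)-2-methylbutanoic acid
Conditions: Ru(OAc)2[(R)-H8-BINAP] (0.5 mol%), H2 (4 atm), MeOH, 20 °C
Reagents that add atoms: none
Why: Carboxylate-directed asymmetric hydrogenation of the trisubstituted alkene adds H2 to one enantioface; the (R)-ligand is the one that gives the (R)-acid (about 97% ee expected), which sets the only stereocentre of this fragment.

Step 2
Reactants: 2 (R)-2-methylbutanoic acid
Product: 3 (R)-2-methylbutan-1-ol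
Conditions: LiAlH4, Et2O, 0 °C to rt; H2O, NaOH work-up
Reagents that add atoms: none
Why: Hydride reduction of the acid to the primary alcohol; the α-stereocentre of the aluminium carboxylate is not deprotonated and is retained.

Step 3
Reactants: 4 1,4-dibromobutane-2,3-dione
Product: 6 1,4-bis(triphenylphosphoranylidene)butane-2,3-dione, via bis-phosphonium dibromide 5 (not isolated)
Conditions: PPh3 (2.05 equiv), THF, rt; then aq. Na2CO3, CH2Cl2
Reagents that add atoms: triphenylphosphine, c1ccc(cc1)P(c1ccccc1)c1ccccc1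
Why: Double SN2 quaternisation of triphenylphosphine by the bis(α-bromo ketone), then carbonate deprotonation of the acidic phosphonium CH2 groups, gives the carbonyl-stabilised bis-ylide (phosphonium salt formation and ylide generation).

Step 4
Reactants: 3 (R)-2-methylbutan-1-ol; 6 1,4-bis(triphenylphosphoranylidene)butane-2,3-dione (2 equiv)
Product: 8 (4E,6R)-6-methyl-1-(triphenylphosphoranylidene)oct-4-ene-2,3-dione, via (R)-2-methylbutanal 7 (not isolated)
Conditions: (COCl)2, DMSO, i-Pr2NEt, CH2Cl2, −78 °C; cold water wash; solution added to 6, CH2Cl2, 0 °C to rt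
Reagents that add atoms: none
Why: Swern oxidation then Wittig olefination with a carbonyl-stabilised ylide gives the E-enone; the excess of 6 and the lower nucleophilicity of the remaining ylide once it is conjugated to the new ene-dione hold the reaction at mono-olefination, and the α-stereocentre of 7 survives because the aldehyde is used cold and at once.

Step 5
Reactants: 9 glutaconaldehyde potassium salt
Product: 10 (2E,4E)-5-bromopenta-2,4-dienal
Conditions: Ph3PBr2, CH2Cl2, 0 °C to rt
Reagents that add atoms: dibromotriphenylphosphorane, BrP(Br)(c1ccccc1)(c1ccccc1)c1ccccc1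
Why: Deoxybromination of a vinylogous carboxylate: O-phosphonium formation, then addition–elimination of bromide with loss of Ph3PO, gives the thermodynamically favoured E,E bromodienal.

Step 6
Reactants: 10 (2E,4E)-5-bromopenta-2,4-dienal; 11 (triphenylphosphoranylidene)acetaldehyde
Product: 12 (2E,4E,6E)-7-bromohepta-2,4,6-trienal
Conditions: toluene, 40 °C, dark
Reagents that add atoms: none
Why: Wittig two-carbon homologation with a formyl-stabilised ylide is E-selective and stops after one cycle because the trienal is less electrophilic than the dienal.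

Step 7
Reactants: 12 (2E,4E,6E)-7-bromohepta-2,4,6-trienal; 13 (E)-1,2-bis(tributylstannyl)ethene (3 equiv)
Product: 14 (2E,4E,6E,8E)-9-(tributylstannyl)nona-2,4,6,8-tetraenal
Conditions: PdCl2(MeCN)2 (5 mol%), DMF, 23 °C, dark
Reagents that add atoms: none
Why: Stille coupling: zerovalent palladium inserts into the aldehyde-activated alkenyl bromide and transmetalates one tin of the excess distannane, with retention of both alkene geometries.

Step 8
Reactants: 8 (4E,6R)-6-methyl-1-(triphenylphosphoranylidene)oct-4-ene-2,3-dione; 14 (2E,4E,6E,8E)-9-(tributylstannyl)nona-2,4,6,8-tetraenal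
Product: 15 (3R,4E,8E,10E,12E,14E,16E)-3-methyl-17-(tributylstannyl)heptadeca-4,8,10,12,14,16-hexaene-6,7-dione
Conditions: toluene, 45 °C, dark, Ar
Reagents that add atoms: none
Why: Wittig olefination with the keto-stabilised ylide builds the C8=C9 alkene E-selectively under neutral conditions that leave the alkenylstannane and the 1,2-dione untouched.

Step 9
Reactants: 16 3,3-diethoxypropan-1-ol
Product: 17 3,3-diethoxypropanal
Conditions: (COCl)2, DMSO, Et3N, CH2Cl2, −78 °C to 0 °C
Reagents that add atoms: none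
Why: Swern oxidation under basic, anhydrous conditions that keep the acetal intact.

Step 10
Reactants: 17 3,3-diethoxypropanal; 18 2,2-dimethyl-1,3-dioxan-5-one
Product: 19 (4R)-4-[(1R)-3,3-diethoxy-1-hydroxypropyl]-2,2-dimethyl-1,3-dioxan-5-one
Conditions: D-proline (30 mol%), DMF, 4 °C, 5 d
Reagents that add atoms: none
Why: Proline-catalysed direct aldol reaction through the enamine of the dioxanone (hydrogen-bonded Houk–List transition state) gives the anti aldol; D-proline delivers the (4R,1'R) isomer, which sets ring C2 and C3 as the first stereocentres of this fragment (over 90% ee and high anti selectivity expected for this donor).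

Step 11
Reactants: 19 (4R)-4-[(1R)-3,3-diethoxy-1-hydroxypropyl]-2,2-dimethyl-1,3-dioxan-5-one
Product: 21 1-[(2R,3R)-5-ethoxy-3-hydroxytetrahydrofuran-2-yl]-2-hydroxyethan-1-one as a mixture of C5 epimers, via open-chain triol ketone 20 (not isolated)
Conditions: TsOH·H2O (5 mol%), EtOH, rt; Et3N quench
Reagents that add atoms: none
Why: Acid-catalysed transketalisation frees the diol and the hydroxyl on the ketone α-carbon closes onto the acetal carbon (Fischer-type glycosidation; the five-membered ring is favoured over four- and seven-membered alternatives), which forms the tetrahydrofuran ring without touching C2 or C3; the anomeric mixture converges in step 13.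

Step 12
Reactants: 21 1-[(2R,3R)-5-ethoxy-3-hydroxytetrahydrofuran-2-yl]-2-hydroxyethan-1-one
Product: 22 methyl (2R,3R)-5-ethoxy-3-hydroxytetrahydrofuran-2-carboxylate (mixture of C5 epimers)
Conditions: Pb(OAc)4 (1.1 equiv), MeOH/CH2Cl2 1:1, 0 °C
Reagents that add atoms: methanol, CO
Why: Criegee cleavage of the α-ketol as its methanol hemiketal by lead tetraacetate gives the methyl ester and formaldehyde directly; the secondary alcohol and the acetal are inert and ring C2 is not epimerised.

Step 13
Reactants: 22 methyl (2R,3R)-5-ethoxy-3-hydroxytetrahydrofuran-2-carboxylate; 23 (E)-trimethyl[2-(4,4,5,5-tetramethyl-1,3,2-dioxaborolan-2-yl)ethenyl]silane (1.5 equiv)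
Product: 24 methyl (2R,3R,5R)-3-hydroxy-5-[(E)-2-(trimethylsilyl)ethenyl]tetrahydrofuran-2-carboxylate
Conditions: (PhO)2P(O)OH (10 mol%), HFIP/CH2Cl2 1:4, 4 Å MS, −20 to 0 °C; aq. NaHCO3
Reagents that add atoms: none
Why: Proposed new method: acid-catalysed ionisation of either anomer of 22 in the ionising solvent gives the 2-deoxyfuranosyl oxocarbenium ion while the free C3 hydroxyl binds the boron of 23 as a tetracoordinate boronate, whose alkenyl group then migrates to C5 through a six-membered chair transition state on the face that carries O3, so the C5–C19 bond forms cis to the hydroxyl (5R), an outcome reinforced by the intrinsic inside-attack preference of 3-oxygenated five-membered oxocarbenium ions; the closest known reactions are the Petasis borono-Mannich reaction, hydroxyl-directed alkenylboronate additions to cyclic N-acyliminium ions and Lewis-acid additions of alkenyltrifluoroborates to cyclic acetals, none of which has been shown for a 1,3-related hydroxyl steering a boronate onto an unactivated furanosyl cation.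

Step 14
Reactants: 24 methyl (2R,3R,5R)-3-hydroxy-5-[(E)-2-(trimethylsilyl)ethenyl]tetrahydrofuran-2-carboxylate
Product: 25 methyl (2R,3R,5R)-3-hydroxy-5-[(E)-2-iodoethenyl]tetrahydrofuran-2-carboxylate
Conditions: NIS (1.2 equiv), HFIP, 0 °C, 10 min
Reagents that add atoms: N-iodosuccinimide, O=C1CCC(=O)N1I
Why: Iododesilylation (ipso substitution of the alkenylsilane through a β-silyl-stabilised cation) replaces silicon by iodine with retention of the E geometry.

Step 15
Reactants: 25 methyl (2R,3R,5R)-3-hydroxy-5-[(E)-2-iodoethenyl]tetrahydrofuran-2-carboxylate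
Product: 26 (2R,3R,5R)-3-hydroxy-5-[(E)-2-iodoethenyl]tetrahydrofuran-2-carboxylic acid
Conditions: LiOH·H2O (2 equiv), THF/H2O 3:1, 0 °C; 1 M HCl to pH 3
Reagents that add atoms: lithium hydroxide, [Li+].[OH-]
Why: Saponification of the methyl ester at 0 °C; the alkenyl iodide and the ring stereocentres are stable to cold hydroxide.

Step 16
Reactants: 15 (3R,4E,8E,10E,12E,14E,16E)-3-methyl-17-(tributylstannyl)heptadeca-4,8,10,12,14,16-hexaene-6,7-dione; 26 (2R,3R,5R)-3-hydroxy-5-[(E)-2-iodoethenyl]tetrahydrofuran-2-carboxylic acid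
Product: 27 (2R,3R,5R)-3-hydroxy-5-[(1E,3E,5E,7E,9E,11E,15E,17R)-17-methyl-13,14-dioxononadeca-1,3,5,7,9,11,15-heptaen-1-yl]tetrahydrofuran-2-carboxylic acid (CNP0156165.1)
Conditions: Pd2(dba)3 (5 mol%), AsPh3 (20 mol%), DMF, 23 °C, dark, Ar
Reagents that add atoms: none
Why: Stille coupling between the alkenyl iodide and the polyenylstannane under neutral zerovalent palladium conditions joins C17 to C18 with retention of all alkene geometries and tolerates the free acid, the alcohol and the 1,2-dione, so the target is obtained without a deprotection.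

**Compound list**

1 | tiglic acid ((2E)-2-methylbut-2-enoic acid) | C/C=C(\C)C(=O)O | starting material
2 | (R)-2-methylbutanoic acid | CC[C@@H](C)C(=O)O | intermediate
3 | (R)-2-methylbutan-1-ol | CC[C@@H](C)CO | intermediate
4 | 1,4-dibromobutane-2,3-dione | BrCC(=O)C(=O)CBr | starting material
5 | (2,3-dioxobutane-1,4-diyl)bis(triphenylphosphonium) dibromide | [Br-].[Br-].O=C(C[P+](c1ccccc1)(c1ccccc1)c1ccccc1)C(=O)C[P+](c1ccccc1)(c1ccccc1)c1ccccc1 | intermediate
6 | 1,4-bis(triphenylphosphoranylidene)butane-2,3-dione | O=C(C=P(c1ccccc1)(c1ccccc1)c1ccccc1)C(=O)C=P(c1ccccc1)(c1ccccc1)c1ccccc1 | intermediate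
7 | (R)-2-methylbutanal | CC[C@@H](C)C=O | intermediate
8 | (4E,6R)-6-methyl-1-(triphenylphosphoranylidene)oct-4-ene-2,3-dione | CC[C@@H](C)/C=C/C(=O)C(=O)C=P(c1ccccc1)(c1ccccc1)c1ccccc1 | intermediate
9 | glutaconaldehyde potassium salt (potassium (1E,3E)-5-oxopenta-1,3-dien-1-olate) | [K+].[O-]/C=C/C=C/C=O | starting material
10 | (2E,4E)-5-bromopenta-2,4-dienal | Br/C=C/C=C/C=O | intermediate
11 | (triphenylphosphoranylidene)acetaldehyde | O=CC=P(c1ccccc1)(c1ccccc1)c1ccccc1 | starting material
12 | (2E,4E,6E)-7-bromohepta-2,4,6-trienal | Br/C=C/C=C/C=C/C=O | intermediate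
13 | (E)-1,2-bis(tributylstannyl)ethene | CCCC[Sn](CCCC)(CCCC)/C=C/[Sn](CCCC)(CCCC)CCCC | starting material
14 | (2E,4E,6E,8E)-9-(tributylstannyl)nona-2,4,6,8-tetraenal | O=C/C=C/C=C/C=C/C=C/[Sn](CCCC)(CCCC)CCCC | intermediate
15 | (3R,4E,8E,10E,12E,14E,16E)-3-methyl-17-(tributylstannyl)heptadeca-4,8,10,12,14,16-hexaene-6,7-dione | CC[C@@H](C)/C=C/C(=O)C(=O)/C=C/C=C/C=C/C=C/C=C/[Sn](CCCC)(CCCC)CCCC | intermediate
16 | 3,3-diethoxypropan-1-ol | CCOC(CCO)OCC | starting material
17 | 3,3-diethoxypropanal | CCOC(CC=O)OCC | intermediate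
18 | 2,2-dimethyl-1,3-dioxan-5-one | CC1(C)OCC(=O)CO1 | starting material
19 | (4R)-4-[(1R)-3,3-diethoxy-1-hydroxypropyl]-2,2-dimethyl-1,3-dioxan-5-one | CCOC(OCC)C[C@@H](O)[C@H]1OC(C)(C)OCC1=O | intermediate
20 | (3R,4R)-6,6-diethoxy-1,3,4-trihydroxyhexan-2-one | CCOC(OCC)C[C@@H](O)[C@@H](O)C(=O)CO | intermediate
21 | 1-[(2R,3R)-5-ethoxy-3-hydroxytetrahydrofuran-2-yl]-2-hydroxyethan-1-one (C5 epimers) | CCOC1C[C@@H](O)[C@H](C(=O)CO)O1 | intermediate
22 | methyl (2R,3R)-5-ethoxy-3-hydroxytetrahydrofuran-2-carboxylate (C5 epimers) | CCOC1C[C@@H](O)[C@H](C(=O)OC)O1 | intermediate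
23 | (E)-trimethyl[2-(4,4,5,5-tetramethyl-1,3,2-dioxaborolan-2-yl)ethenyl]silane | C[Si](C)(C)/C=C/B1OC(C)(C)C(C)(C)O1 | starting material
24 | methyl (2R,3R,5R)-3-hydroxy-5-[(E)-2-(trimethylsilyl)ethenyl]tetrahydrofuran-2-carboxylate | C[Si](C)(C)/C=C/[C@H]1C[C@@H](O)[C@H](C(=O)OC)O1 | intermediate
25 | methyl (2R,3R,5R)-3-hydroxy-5-[(E)-2-iodoethenyl]tetrahydrofuran-2-carboxylate | I/C=C/[C@H]1C[C@@H](O)[C@H](C(=O)OC)O1 | intermediate
26 | (2R,3R,5R)-3-hydroxy-5-[(E)-2-iodoethenyl]tetrahydrofuran-2-carboxylic acid | I/C=C/[C@H]1C[C@@H](O)[C@H](C(=O)O)O1 | intermediate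
27 | (2R,3R,5R)-3-hydroxy-5-[(1E,3E,5E,7E,9E,11E,15E,17R)-17-methyl-13,14-dioxononadeca-1,3,5,7,9,11,15-heptaen-1-yl]tetrahydrofuran-2-carboxylic acid | CC[C@@H](C)/C=C/C(=O)C(=O)/C=C/C=C/C=C/C=C/C=C/C=C/[C@H]1C[C@@H](O)[C@H](C(=O)O)O1 | target

**Step count and risks**

Total: 16 steps. Longest linear sequence: 8 steps (steps 9 to 16).

The three steps most likely to fail:

Step 13 (the proposed new step). The boronate may not transfer, or the oxocarbenium ion may collapse to a furan. The fallback uses known chemistry and sets out from 22. TBSOTf with 2,6-lutidine gives methyl (2R,3R)-3-[(tert-butyldimethylsilyl)oxy]-5-ethoxytetrahydrofuran-2-carboxylate F4. Potassium (trimethylsilyl)ethynyltrifluoroborate with BF3·OEt2 in MeCN at −40 °C adds to the oxocarbenium ion by inside attack, cis to the 3-silyloxy group, to give methyl (2R,3R,5R)-3-[(tert-butyldimethylsilyl)oxy]-5-[(trimethylsilyl)ethynyl]tetrahydrofuran-2-carboxylate F5. K2CO3 in MeOH gives methyl (2R,3R,5R)-3-[(tert-butyldimethylsilyl)oxy]-5-ethynyltetrahydrofuran-2-carboxylate F6. Hydrozirconation with Cp2Zr(H)Cl followed by I2 gives methyl (2R,3R,5R)-3-[(tert-butyldimethylsilyl)oxy]-5-[(E)-2-iodoethenyl]tetrahydrofuran-2-carboxylate F7. HF·pyridine removes the silyl ether and the route is rejoined at 25.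

Step 10. The acetal aldehyde 17 can lose ethanol to 3-ethoxyacrolein or self-condense under amine catalysis. The fallback carries ring C5 at the alcohol oxidation level and oxidises it only after the aldol; it sets out from 18. D-proline-catalysed aldol with achiral 3-[(tert-butyldimethylsilyl)oxy]propanal gives (4R)-4-[(1R)-3-[(tert-butyldimethylsilyl)oxy]-1-hydroxypropyl]-2,2-dimethyl-1,3-dioxan-5-one F1. HF·pyridine in THF gives (4R)-4-[(1R)-1,3-dihydroxypropyl]-2,2-dimethyl-1,3-dioxan-5-one F2. TEMPO (cat.) with PhI(OAc)2 oxidises only the primary alcohol to (3R)-3-[(4R)-2,2-dimethyl-5-oxo-1,3-dioxan-4-yl]-3-hydroxypropanal F3. TsOH in ethanol then removes the acetonide and closes the ethyl furanoside, and the route is rejoined at 21.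

Step 16. The stannyl hexaene-dione 15 may protodestannylate or decompose before it couples. The fallback changes the last bond formed from C17–C18 to C8=C9, so the dione never meets palladium or tin; it sets out from 26. Stille coupling of 26 with the stannyl tetraenal 14 (Pd2(dba)3, AsPh3, DMF, rt) gives (2R,3R,5R)-3-hydroxy-5-[(1E,3E,5E,7E,9E)-11-oxoundeca-1,3,5,7,9-pentaen-1-yl]tetrahydrofuran-2-carboxylic acid F8. Wittig olefination of F8 with ylide 8 (i-Pr2NEt 1 equiv to hold the acid as its carboxylate, CH2Cl2, 35 °C, dark) then gives 27 directly.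

**Further compounds**

F1 | step 10 | (4R)-4-[(1R)-3-[(tert-butyldimethylsilyl)oxy]-1-hydroxypropyl]-2,2-dimethyl-1,3-dioxan-5-one | CC(C)(C)[Si](C)(C)OCC[C@@H](O)[C@H]1OC(C)(C)OCC1=O
F2 | step 10 | (4R)-4-[(1R)-1,3-dihydroxypropyl]-2,2-dimethyl-1,3-dioxan-5-one | OCC[C@@H](O)[C@H]1OC(C)(C)OCC1=O
F3 | step 10 | (3R)-3-[(4R)-2,2-dimethyl-5-oxo-1,3-dioxan-4-yl]-3-hydroxypropanal | O=CC[C@@H](O)[C@H]1OC(C)(C)OCC1=O
F4 | step 13 | methyl (2R,3R)-3-[(tert-butyldimethylsilyl)oxy]-5-ethoxytetrahydrofuran-2-carboxylate | CCOC1C[C@@H](O[Si](C)(C)C(C)(C)C)[C@H](C(=O)OC)O1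
F5 | step 13 | methyl (2R,3R,5R)-3-[(tert-butyldimethylsilyl)oxy]-5-[(trimethylsilyl)ethynyl]tetrahydrofuran-2-carboxylate | C[Si](C)(C)C#C[C@H]1C[C@@H](O[Si](C)(C)C(C)(C)C)[C@H](C(=O)OC)O1
F6 | step 13 | methyl (2R,3R,5R)-3-[(tert-butyldimethylsilyl)oxy]-5-ethynyltetrahydrofuran-2-carboxylate | C#C[C@H]1C[C@@H](O[Si](C)(C)C(C)(C)C)[C@H](C(=O)OC)O1
F7 | step 13 | methyl (2R,3R,5R)-3-[(tert-butyldimethylsilyl)oxy]-5-[(E)-2-iodoethenyl]tetrahydrofuran-2-carboxylate | I/C=C/[C@H]1C[C@@H](O[Si](C)(C)C(C)(C)C)[C@H](C(=O)OC)O1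
F8 | step 16 | (2R,3R,5R)-3-hydroxy-5-[(1E,3E,5E,7E,9E)-11-oxoundeca-1,3,5,7,9-pentaen-1-yl]tetrahydrofuran-2-carboxylic acid | O=C/C=C/C=C/C=C/C=C/C=C/[C@H]1C[C@@H](O)[C@H](C(=O)O)O1
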